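The C7 phenol oxygen and the ester carbonyl carbon of the target are joined through C8, the benzylic stereocentre and one CH2. Closing them gives a six-membered aryl lactone fused to the benzene ring, which is a 3-propylindan-1-one plus one oxygen atom. The route therefore rests on a Baeyer–Villiger oxygen insertion: a peracid converts (S)-4,6-dimethoxy-3-propylindan-1-one, made by rhodium-catalysed alkene hydroacylation, into the dihydrocoumarin. This forms the aryl C7–O bond and the lactone ring in one operation and leaves the stereocentre untouched. The lactone then masks O7 while the chromanone ring is closed onto O1, and it is opened to the methyl ester before the prenyl group is delivered from O7 to C6.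

Key step: step 4

Remark 1: a 3-substituted indan-1-one can only arise from a 1,1-disubstituted alkene, so the boron partner is the branched pent-1-en-2-yl reagent; a linear pentenyl isomer would lead to a 2-substituted ketone.
Remark 2: compounds 7–9 and 11 are numbered as chroman-2-ones, 12 and 13 as pyrano[2,3-f]chromenes, and 14, 17 and 18 as chroman-4-ones. Lactone O1, C8, C7–O, C6, C5–O and C4a correspond to O7, C6, C5–O, C4a, O1 and C8 of the target.
Remark 3: the senses of induction are assumed by analogy, (R)-BINAP for the (S)-indanone and quinine for the (2R,3S)-chromanone; should either prove opposite, (S)-BINAP or quinidine is used.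

Step 1
Reactants: 1 2-bromopent-1-ene
Product: 3 4,4,5,5-tetramethyl-2-(pent-1-en-2-yl)-1,3,2-dioxaborolane, via pent-1-en-2-ylmagnesium bromide 2 (not isolated)
Conditions: Mg, THF, 45 °C; then i-PrOBpin, −78 °C to rt; aq. NH4Cl
Reagents that add atoms: 2-isopropoxy-4,4,5,5-tetramethyl-1,3,2-dioxaborolane, CC(C)OB1OC(C)(C)C(C)(C)O1; magnesium, [Mg] (kept only in 2)
Why: Magnesium inserts into the vinylic C–Br bond and the Grignard reagent displaces isopropoxide from the borate ester (Grignard borylation), a standard entry to 1,1-disubstituted alkenyl pinacol boronates; no stereocentre is formed.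

Step 2
Reactants: 3 4,4,5,5-tetramethyl-2-(pent-1-en-2-yl)-1,3,2-dioxaborolane; 4 2-bromo-3,5-dimethoxybenzaldehyde
Product: 5 3,5-dimethoxy-2-(pent-1-en-2-yl)benzaldehyde
Conditions: Pd(OAc)2 (cat.), SPhos, K3PO4, PhMe/H2O, 80 °C
Reagents that add atoms: none
Why: Suzuki–Miyaura coupling with a bulky dialkylbiarylphosphine ligand should join the doubly ortho-substituted aryl bromide to the α-branched alkenyl boronate while the free aldehyde is tolerated; no stereocentre is formed.

Step 3
Reactants: 5 3,5-dimethoxy-2-(pent-1-en-2-yl)benzaldehyde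
Product: 6 (S)-4,6-dimethoxy-3-propyl-2,3-dihydro-1H-inden-1-one
Conditions: [Rh(nbd)2]BF4 (5 mol%), (R)-BINAP (5.5 mol%), H2 (catalyst activation) then Ar, CH2Cl2, rt
Reagents that add atoms: none
Why: Intramolecular alkene hydroacylation, well established for 2-(1-alkylvinyl)benzaldehydes: the cationic monovalent rhodium–bisphosphine complex adds into the formyl C–H bond, the hydride is delivered to the internal alkene carbon on the face selected by the chiral ligand (this sets C3 as S), and reductive elimination closes the five-membered ketone.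

Step 4
Reactants: 6 (S)-4,6-dimethoxy-3-propyl-2,3-dihydro-1H-inden-1-one
Product: 7 (S)-5,7-dimethoxy-4-propylchroman-2-one
Conditions: mCPBA (1.3 equiv), CF3CO2H (1 equiv), CH2Cl2, 0 °C to rt, dark; aq. Na2SO3
Reagents that add atoms: 3-chloroperoxybenzoic acid (mCPBA), OOC(=O)c1cccc(Cl)c1
Why: The peracid, activated by CF3CO2H, adds to the C1 carbonyl of 6 to give the tetrahedral Criegee adduct, and the aryl carbon C7a then shifts from C1 to the proximal peroxide oxygen as 3-chlorobenzoate leaves, which creates the aryl C–O bond that becomes C7–O of the target. The closest known reaction type is the Baeyer–Villiger oxidation of indan-1-ones to 3,4-dihydrocoumarins. The six-membered lactone is formed not by a cyclisation but by ring expansion of the five-membered ketone through this 1,2-shift, in which one oxygen atom is inserted between C1 and C7a. No stereocentre is created, and C3 of 6, which is β to the carbonyl and takes no part in bond making or breaking, is carried over unchanged as C4 of 7. The selectivity required is migration of the aryl carbon in preference to the C2 methylene; it rests on the higher migratory aptitude of an sp2 aryl carbon, whose π system stabilises the electron-deficient transition state, over a primary alkyl carbon, and acid catalysis accentuates this preference. Because both methoxy groups are meta to C7a and add nothing to that aptitude, the oxidant is kept to a small excess at low temperature so that neither methylene migration nor peracid attack on the electron-rich ring gains ground.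

Step 5
Reactants: 7 (S)-5,7-dimethoxy-4-propylchroman-2-one
Product: 8 (S)-5,7-dihydroxy-4-propylchroman-2-one
Conditions: BBr3 (3.5 equiv), CH2Cl2, −78 °C to rt; H2O
Reagents that add atoms: none
Why: Lewis acid-mediated ether cleavage: BBr3 coordinates each methoxy oxygen and bromide removes the methyl group by SN2, which the aryl lactone and the benzylic stereocentre should survive (any hydroxy acid formed on work-up re-closes under acid).

Step 6
Reactants: 8 (S)-5,7-dihydroxy-4-propylchroman-2-one
Product: 9 (S)-5-hydroxy-4-propyl-7-(triisopropylsilyloxy)chroman-2-one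
Conditions: TIPSCl (1.05 equiv), imidazole, CH2Cl2, 0 °C
Reagents that add atoms: chlorotriisopropylsilane (TIPSCl), CC(C)[Si](Cl)(C(C)C)C(C)C
Why: Sterically controlled silylation: O7 has two unsubstituted ortho positions whereas O5 is flanked by C4a and the propyl-bearing C4, so one equivalent of the bulky chlorosilane should react at O7 only.

Step 7
Reactants: 9 (S)-5-hydroxy-4-propyl-7-(triisopropylsilyloxy)chroman-2-one; 10 (E)-2-methylbut-2-enoyl chloride (tigloyl chloride)
Product: 11 (S)-5-hydroxy-6-[(E)-2-methylbut-2-enoyl]-4-propyl-7-(triisopropylsilyloxy)chroman-2-one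
Conditions: TiCl4 (2.2 equiv), CH2Cl2, −20 to 0 °C; cold aq. HCl
Reagents that add atoms: none
Why: Titanium-mediated ortho-acylation of a phenol (Friedel–Crafts acylation with Fries-type delivery): the aryloxytitanium species formed at O5 guides the acyl chloride to C6, the only free ortho carbon and the one activated by both flanking oxygens; the product chelate resists further reaction and the (E)-geometry of the acyl group is retained.

Step 8
Reactants: 11 (S)-5-hydroxy-6-[(E)-2-methylbut-2-enoyl]-4-propyl-7-(triisopropylsilyloxy)chroman-2-one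
Product: 12 (2R,3S,10S)-2,3-dimethyl-10-propyl-5-(triisopropylsilyloxy)-2,3,9,10-tetrahydro-4H,8H-pyrano[2,3-f]chromene-4,8-dione
Conditions: quinine (0.3 equiv), PhCl, rt
Reagents that add atoms: none
Why: Cinchona alkaloid-catalysed intramolecular oxa-Michael addition (6-endo-trig), known for ortho-tigloylphenols: the quinuclidine nitrogen activates the 5-OH of 11, C–O bond formation on one enone face sets C2, and kinetic protonation of the enol sets C3 cis to it, while the silyl group on the other ortho oxygen leaves only one direction of closure.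

Step 9
Reactants: 12 (2R,3S,10S)-2,3-dimethyl-10-propyl-5-(triisopropylsilyloxy)-2,3,9,10-tetrahydro-4H,8H-pyrano[2,3-f]chromene-4,8-dione
Product: 14 methyl (3S)-3-[(2R,3S)-5,7-dihydroxy-2,3-dimethyl-4-oxochroman-8-yl]hexanoate, via desilylated lactone 13 (not isolated)
Conditions: KHF2, MeOH, rt; then HCl (1.25 M in MeOH), rt; aq. NaHCO3
Reagents that add atoms: methanol, CO
Why: Bifluoride cleaves the aryl silyl ether under weakly acidic conditions, and acid-catalysed transesterification then opens the activated aryl lactone with methanol to the methyl ester and the free O7 phenol, so that the base-sensitive cis C3 centre never meets a base.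

Step 10
Reactants: 15 2-methylbut-3-en-2-ol
Product: 16 tert-butyl (2-methylbut-3-en-2-yl) carbonate
Conditions: n-BuLi, THF, −78 °C; Boc2O, −78 °C to rt
Reagents that add atoms: di-tert-butyl dicarbonate (Boc2O), CC(C)(C)OC(=O)OC(=O)OC(C)(C)C
Why: Acylation of the lithium tertiary alkoxide with Boc2O gives the mixed carbonate, the usual preparation of tertiary allylic carbonates.

Step 11
Reactants: 14 methyl (3S)-3-[(2R,3S)-5,7-dihydroxy-2,3-dimethyl-4-oxochroman-8-yl]hexanoate; 16 tert-butyl (2-methylbut-3-en-2-yl) carbonate
Product: 17 methyl (3S)-3-{(2R,3S)-5-hydroxy-2,3-dimethyl-7-[(2-methylbut-3-en-2-yl)oxy]-4-oxochroman-8-yl}hexanoate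
Conditions: Pd(PPh3)4 (3 mol%), THF, 0 °C to rt
Reagents that add atoms: none
Why: Palladium-catalysed decarboxylative allylic etherification (Tsuji–Trost type): zerovalent palladium ionises the carbonate, the tert-butoxide released deprotonates the more acidic, non-chelated 7-OH (the 5-OH is hydrogen-bonded to the C4 carbonyl), and the phenoxide attacks the more substituted allyl terminus under kinetic control to give the 1,1-dimethylallyl ether without added base.

Step 12
Reactants: 17 methyl (3S)-3-{(2R,3S)-5-hydroxy-2,3-dimethyl-7-[(2-methylbut-3-en-2-yl)oxy]-4-oxochroman-8-yl}hexanoate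
Product: 18 methyl (3S)-3-[(2R,3S)-5,7-dihydroxy-2,3-dimethyl-6-(3-methylbut-2-en-1-yl)-4-oxochroman-8-yl]hexanoate
Conditions: PhMe, 110 °C, degassed
Reagents that add atoms: none
Why: Aromatic Claisen rearrangement: the [3,3]-sigmatropic shift transfers the allyl unit with allylic inversion from O7 to C6, the only unsubstituted ortho carbon, and tautomerisation gives the C-prenyl phenol; heat alone is used, so no stereocentre is formed or disturbed.

Compound list
1 | 2-bromopent-1-ene | C=C(Br)CCC | starting material
2 | pent-1-en-2-ylmagnesium bromide | C=C(CCC)[Mg]Br | intermediate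
3 | 4,4,5,5-tetramethyl-2-(pent-1-en-2-yl)-1,3,2-dioxaborolane | C=C(CCC)B1OC(C)(C)C(C)(C)O1 | intermediate
4 | 2-bromo-3,5-dimethoxybenzaldehyde | COc1cc(OC)c(Br)c(C=O)c1 | starting material
5 | 3,5-dimethoxy-2-(pent-1-en-2-yl)benzaldehyde | C=C(CCC)c1c(C=O)cc(OC)cc1OC | intermediate
6 | (S)-4,6-dimethoxy-3-propyl-2,3-dihydro-1H-inden-1-one | CCC[C@H]1CC(=O)c2cc(OC)cc(OC)c21 | intermediate
7 | (S)-5,7-dimethoxy-4-propylchroman-2-one | CCC[C@H]1CC(=O)Oc2cc(OC)cc(OC)c21 | intermediate
8 | (S)-5,7-dihydroxy-4-propylchroman-2-one | CCC[C@H]1CC(=O)Oc2cc(O)cc(O)c21 | intermediate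
9 | (S)-5-hydroxy-4-propyl-7-(triisopropylsilyloxy)chroman-2-one | CCC[C@H]1CC(=O)Oc2cc(O[Si](C(C)C)(C(C)C)C(C)C)cc(O)c21 | intermediate
10 | (E)-2-methylbut-2-enoyl chloride (tigloyl chloride) | C/C=C(\C)C(=O)Cl | starting material
11 | (S)-5-hydroxy-6-[(E)-2-methylbut-2-enoyl]-4-propyl-7-(triisopropylsilyloxy)chroman-2-one | CCC[C@H]1CC(=O)Oc2cc(O[Si](C(C)C)(C(C)C)C(C)C)c(C(=O)/C(C)=C/C)c(O)c21 | intermediate
12 | (2R,3S,10S)-2,3-dimethyl-10-propyl-5-(triisopropylsilyloxy)-2,3,9,10-tetrahydro-4H,8H-pyrano[2,3-f]chromene-4,8-dione (cis-2,3-dimethylchromanone whose C7–O and C8 carry the propyl-substituted six-membered lactone) | CCC[C@H]1CC(=O)Oc2cc(O[Si](C(C)C)(C(C)C)C(C)C)c3C(=O)[C@@H](C)[C@@H](C)Oc3c21 | intermediate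
13 | (2R,3S,10S)-5-hydroxy-2,3-dimethyl-10-propyl-2,3,9,10-tetrahydro-4H,8H-pyrano[2,3-f]chromene-4,8-dione | CCC[C@H]1CC(=O)Oc2cc(O)c3C(=O)[C@@H](C)[C@@H](C)Oc3c21 | intermediate
14 | methyl (3S)-3-[(2R,3S)-5,7-dihydroxy-2,3-dimethyl-4-oxochroman-8-yl]hexanoate | CCC[C@@H](CC(=O)OC)c1c(O)cc(O)c2c1O[C@H](C)[C@H](C)C2=O | intermediate
15 | 2-methylbut-3-en-2-ol | CC(C)(O)C=C | starting material
16 | tert-butyl (2-methylbut-3-en-2-yl) carbonate | CC(C)(C)OC(=O)OC(C)(C)C=C | intermediate
17 | methyl (3S)-3-{(2R,3S)-5-hydroxy-2,3-dimethyl-7-[(2-methylbut-3-en-2-yl)oxy]-4-oxochroman-8-yl}hexanoate | CCC[C@@H](CC(=O)OC)c1c(OC(C)(C)C=C)cc(O)c2c1O[C@H](C)[C@H](C)C2=O | intermediate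
18 | methyl (3S)-3-[(2R,3S)-5,7-dihydroxy-2,3-dimethyl-6-(3-methylbut-2-en-1-yl)-4-oxochroman-8-yl]hexanoate | CCC[C@@H](CC(=O)OC)c1c(O)c(CC=C(C)C)c(O)c2c1O[C@H](C)[C@H](C)C2=O | target

Total step count: 12
Longest linear sequence: 11 steps (steps 1–9, 11 and 12; step 10 prepares carbonate 16 on a side branch)

Steps most likely to fail

Step 4. The risk is migration of the C2 methylene in place of the aryl carbon in the Criegee adduct, or peracid attack on the electron-rich ring of substrate or product. The fallback sets out from 6 and returns at 7; it inserts the oxygen at the alcohol oxidation level, where the aryl shift is strongly preferred. NaBH4 in MeOH reduces 6 to (3S)-4,6-dimethoxy-3-propylindan-1-ol F1 (both C1 epimers serve). H2O2 with BF3·OEt2 in Et2O at 0 °C converts it into (3S)-1-hydroperoxy-4,6-dimethoxy-3-propylindane F2. Under the same acid F2 should undergo the Hock rearrangement (aryl shift from C1 to oxygen), and the cyclic oxocarbenium ion is captured by water as the lactol (4S)-5,7-dimethoxy-4-propylchroman-2-ol F3. Oxidation of the lactol with PhI(OAc)2 and catalytic TEMPO in CH2Cl2 gives 7.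

Step 7. The risk is acylation para to the phenol at C8, loss of the silyl ether under the Lewis acid, or acid-induced closure of the new enone to a stereorandom chromanone. The fallback sets out from 9 and returns at 11. Ortho-formylation with MgCl2, Et3N and paraformaldehyde in MeCN at reflux proceeds through the magnesium phenoxide and is strictly ortho to the free phenol; it gives (S)-5-hydroxy-2-oxo-4-propyl-7-(triisopropylsilyloxy)chroman-6-carbaldehyde F4. Chelation-assisted hydroacylation of but-2-yne with [RhCl(cod)]2, dppf and Na2CO3 in toluene at 80 °C then adds the formyl C–H bond syn across the alkyne and gives the (E)-enone 11.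

Step 11. The risk is slow etherification of the ortho-substituted O7, so that re-ionisation by palladium drifts the product to the linear prenyl ether or to C-allylation. The fallback sets out from 14 and returns at 18, by-passing 16 and 17. Iodination with N-iodosuccinimide in MeCN at 0 °C at C6, the only unsubstituted ring carbon, gives methyl (3S)-3-[(2R,3S)-5,7-dihydroxy-6-iodo-2,3-dimethyl-4-oxochroman-8-yl]hexanoate F5. Base-free Stille coupling with tributyl(3-methylbut-2-en-1-yl)stannane and Pd(PPh3)4 in DMF at 70 °C joins the prenyl group at its primary carbon and gives 18.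

Further compounds
F1 | step 4 | (3S)-4,6-dimethoxy-3-propylindan-1-ol | CCC[C@H]1CC(O)c2cc(OC)cc(OC)c21
F2 | step 4 | (3S)-1-hydroperoxy-4,6-dimethoxy-3-propylindane | CCC[C@H]1CC(OO)c2cc(OC)cc(OC)c21
F3 | step 4 | (4S)-5,7-dimethoxy-4-propylchroman-2-ol | CCC[C@H]1CC(O)Oc2cc(OC)cc(OC)c21
F4 | step 7 | (S)-5-hydroxy-2-oxo-4-propyl-7-(triisopropylsilyloxy)chroman-6-carbaldehyde | CCC[C@H]1CC(=O)Oc2cc(O[Si](C(C)C)(C(C)C)C(C)C)c(C=O)c(O)c21
F5 | step 11 | methyl (3S)-3-[(2R,3S)-5,7-dihydroxy-6-iodo-2,3-dimethyl-4-oxochroman-8-yl]hexanoate | CCC[C@@H](CC(=O)OC)c1c(O)c(I)c(O)c2c1O[C@H](C)[C@H](C)C2=O
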